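**Retrosynthetic overview**

1. Numbering used here: cyclohexenone ring C1(H)–C2(=O)–C3H=C4(CH3)–C5(H); cyclobutane C1–C5–C6(CH3)–C11(H); seven-membered ring C5–C6–C7(O-senecioyl)–C8H2–C9(OAc)–C10(CH3)(C12H2O-angeloyl)–C11. Enabling feature: the oxymethyl carbon C12 on quaternary C10 can be re-bonded to the oxygenated C7. The six carbons C12–C10–C11–C5–C6–C7 then form a ring with CH3 on C10 and C6 and oxygen on C12, C7 and C11 (the C11 oxygen being a later leaving group). This is the pattern of 2,5-dimethoxy-3,6-dimethylphenol, i.e. a 1-methoxypentadienyl cation C7–C6–C5–C11–C10 spanned by the C12 carbonyl, with C8–C9 as a two-carbon bridge across C7/C10 of a bicyclo[3.2.1]octane.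
2. The three esters are removed last; C9–OAc and C7–OH come from a C9-hydroxy C7-ketone by an Evans–Tishchenko reaction, and C12H2OH from a C12 aldehyde.
3. The C12–C7 bond is re-formed (retron of an alkoxy-radical β-fragmentation) to give a caged C12 carbinol; the cyclobutane is opened at C1–C11 (enolate alkylation) and the cyclohexenone ring at C1–C6 and C4–C5 (Diels–Alder reaction on a bicyclo[3.2.1]octenone).
4. Key disconnection: C7–C8 and C9–C10 together, a cationic (5+2) cycloaddition of ortho-quinone monoketal 4 with benzyl vinyl ether 5.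
5. Ring order: bicyclo[3.2.1]octane (five-membered ring C7–C8–C9–C10–C12, latent seven-membered ring), then the cyclohexenone ring, then the cyclobutane, then opening of the C12 bridge to free the seven-membered ring.

Key step: step 4

Remark: the C12 ester is read from the SMILES as the (Z)-2-methylbut-2-enoate (angelate).
Remark: the sense of induction of the chiral acid in step 4 cannot be predicted with certainty; the enantiomer of the acid that delivers 8 is fixed in a first screen and the route is written for it.

**Route**

Step 1
Reactants: 1 1,4-dimethoxy-2,5-dimethylbenzene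
Product: 2 1-bromo-2,5-dimethoxy-3,6-dimethylbenzene
Conditions: N-bromosuccinimide (1.0 equiv), MeCN, 25 °C
Reagents that add atoms: N-bromosuccinimide, O=C1CCC(=O)N1Br
Why: electrophilic aromatic bromination of the electron-rich arene, whose two free positions are equivalent, so one monobromide should form.

Step 2
Reactants: 2 1-bromo-2,5-dimethoxy-3,6-dimethylbenzene
Product: 3 2,5-dimethoxy-3,6-dimethylphenol
Conditions: n-C4H9Li, THF, −78 °C; B(OCH3)3; then H2O2, NaOH, 0 °C
Reagents that add atoms: hydrogen peroxide, OO
Why: bromine–lithium exchange, borylation and oxidative C–B to C–O conversion is the standard one-pot route from an aryl bromide to a phenol.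

Step 3
Reactants: 3 2,5-dimethoxy-3,6-dimethylphenol
Product: 4 3,6,6-trimethoxy-2,5-dimethylcyclohexa-2,4-dien-1-one
Conditions: PhI(OAc)2, MeOH, 0 °C
Reagents that add atoms: methanol, CO
Why: oxidative dearomatization of a 2-methoxyphenol in methanol gives the ortho-quinone monoketal because methanol adds to the ring carbon that carries the cation-stabilizing methoxy group, and the trisubstituted dienone should resist Diels–Alder dimerization long enough to be used.

Step 4
Reactants: 4 3,6,6-trimethoxy-2,5-dimethylcyclohexa-2,4-dien-1-one; 5 benzyl vinyl ether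
Product: 8 7-endo-(benzyloxy)-5-methoxy-1,4-dimethylbicyclo[3.2.1]oct-3-ene-2,8-dione, via methoxyphenoxonium cation 6 (not isolated), via O-methyl oxocarbenium cycloadduct 7 (not isolated)
Conditions: 3,3'-bis(2,4,6-triisopropylphenyl)-1,1'-binaphthyl-2,2'-diyl N-triflylphosphoramide (C51H57F3NO5PS, 10 mol %; whichever antipode gives 8 as drawn), 5 (3 equiv), CH2Cl2, −78 → −40 °C; then 1 M HCl, THF, 0 °C
Reagents that add atoms: water, O
Why: Proposed new method: the chiral acid ionizes ketal 4 to the 1-methoxypentadienyl cation 6, held as a contact ion pair with the chiral phosphoramidate; the CH2 terminus of 5 attacks the oxocarbenium carbon C7 (C7–C8 bond) and the benzyloxycarbenium ion at C9 is then captured in a 5-exo-trig closure by C10, the nucleophilic α-carbon of the vinylogous ester (C9–C10 bond, quaternary C10), which closes the five-membered ring C7–C8–C9–C10–C12 and completes bicyclooctane 7, whose O-methyl oxocarbenium unit is hydrolysed on work-up to 8. The closest known reaction type is the acid-promoted cationic (5+2) cycloaddition of quinone-monoketal-derived pentadienyl cations with electron-rich alkenes (perezone-type), together with chiral-acid ion-pair catalysis of additions to oxocarbenium ions and of (3+2) couplings of quinone monoketals; new is the counter-anion-controlled enantioselective (5+2) mode with a simple vinyl ether. Regiochemistry should follow from the methoxy group on C11, which lowers the electrophilicity of C5 and C10 (first bond at C7, not at the free position C5 with rearomatization) and makes C10 the nucleophile of the closure; a kinetically formed O-closed (3+2) acetal should re-ionize under the acid and funnel to the C-closed product. C7 and C10 are necessarily cis through the one-carbon bridge, their absolute configuration is set in the first bond formation by the face of ion pair 6 left open by the chiral anion, and C9 is set in the closure, the benzyloxy group being expected endo, under the developing allyl-cation bridge and away from the C12 carbonyl.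

Step 5
Reactants: 8 7-endo-(benzyloxy)-5-methoxy-1,4-dimethylbicyclo[3.2.1]oct-3-ene-2,8-dione
Product: 9 7-endo-(benzyloxy)-8-hydroxy-5-methoxy-1,4-dimethylbicyclo[3.2.1]oct-3-en-2-one (hydroxyl over the C6–C7 bridge)
Conditions: NaBH4, MeOH–CH2Cl2, −78 °C
Reagents that add atoms: none
Why: chemoselective borohydride reduction of the strained bridging ketone (target C12) over the conjugated enone carbonyl, with hydride expected from the side of the flat enone bridge (as with 7-norbornenone) so that the hydroxyl points over the two-carbon bridge.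

Step 6
Reactants: 9 bridging carbinol
Product: 10 8-O-tert-butyldimethylsilyl ether of 9
Conditions: tert-butyldimethylsilyl triflate, 2,6-lutidine, CH2Cl2, 0 °C
Reagents that add atoms: tert-butyldimethylsilyl trifluoromethanesulfonate, CC(C)(C)[Si](C)(C)OS(=O)(=O)C(F)(F)F
Why: silyl triflate silylation of a hindered secondary alcohol, which masks the C12 oxygen so that only the C11 hydroxyl is sulfonylated later.

Step 7
Reactants: 11 pentane-2,4-dione; 12 dimethylamine
Product: 13 (E)-4-(dimethylamino)pent-3-en-2-one
Conditions: Me2NH (2 M in THF), MgSO4, 25 °C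
Reagents that add atoms: none
Why: condensation of a 1,3-diketone with a secondary amine gives the vinylogous amide, the E isomer being the stable form of tertiary enaminones.

Step 8
Reactants: 13 (E)-4-(dimethylamino)pent-3-en-2-one
Product: 14 (E)-4-(tert-butyldimethylsilyloxy)-N,N-dimethylpenta-2,4-dien-2-amine
Conditions: KN(SiMe3)2, THF, −78 °C; tert-butyldimethylsilyl chloride
Reagents that add atoms: tert-butyldimethylsilyl chloride, CC(C)(C)[Si](C)(C)Cl
Why: kinetic deprotonation of the methyl ketone terminus of the vinylogous amide and O-silylation is the standard preparation of 1-amino-3-siloxy dienes.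

Step 9
Reactants: 10 silyl ether enone; 14 amino siloxy diene
Product: 15 exo cis Diels–Alder adduct (new bonds C1–C6 and C4–C5; silyl enol ether C2=C3; dimethylamino and methyl on C4)
Conditions: 14 (3 equiv), PhMe, 110 °C, sealed tube
Reagents that add atoms: none
Why: Diels–Alder reaction of a highly electron-rich 1-amino-3-siloxy diene with the strained bicyclic enone, in which the CH2 terminus bonds to the β-carbon C6 (quaternary centre) and the amino-bearing terminus to the α-carbon C5, and the diene adds cis to the exo face (side of the C12 hydrogen) because the endo face is screened by the C8–C9 bridge and its endo benzyloxy group; this sets C5 and C6.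

Step 10
Reactants: 15 Diels–Alder adduct
Product: 17 tricyclic C11-endo-hydroxy enone, via C11 alcohol silyl enol ether 16 (not isolated)
Conditions: LiAlH4, THF, −78 → −20 °C; then 1 M HCl, THF, 0 → 25 °C
Reagents that add atoms: none
Why: hydride reduction of the only free ketone (C11) while the enone is masked, with axial delivery from the exo face expected because the equatorial trajectory runs into the endo benzyloxy group, giving the equatorial (endo) alcohol; aqueous acid then hydrolyses the silyl enol ether and eliminates dimethylamine from the β-amino ketone to the C3=C4 enone.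

Step 11
Reactants: 17 tricyclic hydroxy enone
Product: 18 C11 triflate
Conditions: (CF3SO2)2O, pyridine, CH2Cl2, −40 → 0 °C
Reagents that add atoms: trifluoromethanesulfonic anhydride, O=S(=O)(OS(=O)(=O)C(F)(F)F)C(F)(F)F
Why: O-sulfonylation with retention at C11 installs a leaving group with no acidic hydrogen that is reactive enough for displacement at a carbon next to the quaternary C10.

Step 12
Reactants: 18 C11 triflate
Product: 19 tetracyclic cage enone (cyclobutane C1–C5–C6–C11 closed; C12 bridge still in place)
Conditions: KN(SiMe3)2, THF, −78 → 0 °C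
Reagents that add atoms: none
Why: intramolecular alkylation of the kinetic α'-enolate of the enone (C1) by the C11 triflate (4-exo-tet, SN2 with inversion), a cyclobutane closure precedented for cis-fused bicyclic keto sulfonates and here preorganized because the axial C1 substituent on C6 lies 1,3-syn to C11 and opposite the equatorial leaving group; the cage fixes the configurations of C1 and C11.

Step 13
Reactants: 19 cage silyl ether
Product: 20 cage C12 carbinol
Conditions: Bu4NF, THF, 50 °C
Reagents that add atoms: none
Why: fluoride cleavage of the silyl ether frees the bridging carbinol without touching the enone, the benzyl ether or the bridgehead methyl ether.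

Step 14
Reactants: 20 cage C12 carbinol
Product: 22 tricyclic C12 aldehyde C7 ketone (bicyclo[4.1.1]octane fused to the bicyclo[3.1.1]heptenone), via acetoxy methoxy ketal 21 (not isolated)
Conditions: PhI(OAc)2, I2, CH2Cl2, visible light, 25 °C; then AcOH, H2O–THF
Reagents that add atoms: water, O; (diacetoxyiodo)benzene, CC(=O)OI(OC(C)=O)c1ccccc1 (acetoxy group of intermediate 21 only)
Why: alkoxy-radical β-fragmentation under hypoiodite conditions, in which the C12 oxygen radical cleaves the C12–C7 bond to the methoxy-stabilized tertiary C7 radical in preference to the C10 radical with release of cage strain, the radical is oxidized and trapped as ketal 21 faster than cyclobutylcarbinyl opening, and hydrolysis gives the C7 ketone while C12 emerges as the aldehyde.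

Step 15
Reactants: 22 keto aldehyde
Product: 23 C12 primary alcohol (C2 enone and C7 ketone intact)
Conditions: NaBH(OAc)3, AcOH (cat.), CH2Cl2, 25 °C
Reagents that add atoms: none
Why: triacetoxyborohydride reduces aldehydes but not ketones under these conditions, so the neopentyl aldehyde should be reduced selectively.

Step 16
Reactants: 23 C12 primary alcohol; 24 angelic acid ((Z)-2-methylbut-2-enoic acid)
Product: 26 C12 angelate, via angelic trichlorobenzoic anhydride 25 (not isolated)
Conditions: 24, 2,4,6-trichlorobenzoyl chloride, Et3N, PhMe, 25 °C; then 23, 80 °C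
Reagents that add atoms: none
Why: Yamaguchi-type esterification through the mixed anhydride without a nucleophilic amine catalyst, the established way to acylate with angelic acid without Z to E isomerization.

Step 17
Reactants: 26 C12 angelate benzyl ether
Product: 27 C9 alcohol (β-hydroxy ketone C9–OH/C7=O)
Conditions: BCl3, pentamethylbenzene, CH2Cl2, −78 °C
Reagents that add atoms: none
Why: Lewis-acid debenzylation with a non-Lewis-basic benzyl-cation scavenger, which at −78 °C should spare the enone, the ketone, the cyclobutane and the unsaturated ester.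

Step 18
Reactants: 27 β-hydroxy ketone; 28 acetaldehyde
Product: 29 C9 acetate C7 alcohol
Conditions: 28 (10 equiv), SmI2 (0.3 equiv), THF, −10 °C
Reagents that add atoms: none
Why: Evans–Tishchenko reaction, in which the samarium-bound hemiacetal of the C9 hydroxyl with acetaldehyde delivers hydride intramolecularly to the C7 ketone from the face of the C9 oxygen, so the new C7 hydroxyl is trans (1,3-anti) to C9–O and the C9 oxygen ends as the acetate.

Step 19
Reactants: 29 C9 acetate C7 alcohol; 30 3-methylbut-2-enoic acid
Product: 32 target triester, via senecioic trichlorobenzoic anhydride 31 (not isolated)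
Conditions: 30, 2,4,6-trichlorobenzoyl chloride, Et3N, 4-(dimethylamino)pyridine, PhMe, 25 → 60 °C
Reagents that add atoms: none
Why: Yamaguchi esterification acylates the hindered secondary C7 alcohol under conditions that leave the acetate, the angelate and the enone untouched.

**Compound list**

1 | 1,4-dimethoxy-2,5-dimethylbenzene | COc1cc(C)c(OC)cc1C | starting material
2 | 1-bromo-2,5-dimethoxy-3,6-dimethylbenzene | Brc1c(C)c(OC)cc(C)c1OC | intermediate
3 | 2,5-dimethoxy-3,6-dimethylphenol | Oc1c(C)c(OC)cc(C)c1OC | intermediate
4 | 3,6,6-trimethoxy-2,5-dimethylcyclohexa-2,4-dien-1-one (ortho-quinone monoketal) | O=C1C(C)=C(OC)C=C(C)C1(OC)OC | intermediate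
5 | benzyl vinyl ether | C=COCc1ccccc1 | starting material
6 | 2-methoxyphenoxonium (1-methoxypentadienyl) cation from 4, as ion pair with the catalyst anion | C[O+]=C1C(C)=CC(OC)=C(C)C1=O | intermediate (not isolated)
7 | O-methyl oxocarbenium ion of cycloadduct 8 (methylated at the C2 carbonyl oxygen) | O=C1[C@]2(C)C(=[O+]C)C=C(C)[C@@]1(OC)C[C@H]2OCc1ccccc1 | intermediate (not isolated)
8 | 7-endo-(benzyloxy)-5-methoxy-1,4-dimethylbicyclo[3.2.1]oct-3-ene-2,8-dione (bicyclooctane C1, C2, C3, C4, C5, C6, C7, C8 = target C10, C11, C5, C6, C7, C8, C9, C12) | O=C1[C@]2(C)C(=O)C=C(C)[C@@]1(OC)C[C@H]2OCc1ccccc1 | intermediate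
9 | 7-endo-(benzyloxy)-8-hydroxy-5-methoxy-1,4-dimethylbicyclo[3.2.1]oct-3-en-2-one, hydroxyl over the C6–C7 bridge | O[C@H]1[C@]2(C)C(=O)C=C(C)[C@@]1(OC)C[C@H]2OCc1ccccc1 | intermediate
10 | 8-O-tert-butyldimethylsilyl ether of 9 | CC(C)(C)[Si](C)(C)O[C@H]1[C@]2(C)C(=O)C=C(C)[C@@]1(OC)C[C@H]2OCc1ccccc1 | intermediate
11 | pentane-2,4-dione | CC(=O)CC(C)=O | starting material
12 | dimethylamine | CNC | starting material
13 | (E)-4-(dimethylamino)pent-3-en-2-one | CC(=O)/C=C(\C)N(C)C | intermediate
14 | (E)-4-(tert-butyldimethylsilyloxy)-N,N-dimethylpenta-2,4-dien-2-amine | C=C(O[Si](C)(C)C(C)(C)C)/C=C(\C)N(C)C | intermediate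
15 | exo cis Diels–Alder adduct of 10 and 14: C11 ketone, silyl enol ether C2=C3, NMe2 and CH3 on C4 (C4 epimers, configuration immaterial) | CC(C)(C)[Si](C)(C)O[C@H]1[C@]2(C)C(=O)[C@@H]3C(C)(N(C)C)C=C(O[Si](C)(C)C(C)(C)C)C[C@]3(C)[C@@]1(OC)C[C@H]2OCc1ccccc1 | intermediate
16 | C11 endo alcohol of 15 (silyl enol ether and amine still present) | CC(C)(C)[Si](C)(C)O[C@H]1[C@]2(C)[C@@H](O)[C@@H]3C(C)(N(C)C)C=C(O[Si](C)(C)C(C)(C)C)C[C@]3(C)[C@@]1(OC)C[C@H]2OCc1ccccc1 | intermediate (not isolated)
17 | tricyclic C11-endo-hydroxy enone (cyclohexenone ring C1–C6 fused to the bicyclo[3.2.1]octane) | CC(C)(C)[Si](C)(C)O[C@H]1[C@]2(C)[C@@H](O)[C@@H]3C(C)=CC(=O)C[C@]3(C)[C@@]1(OC)C[C@H]2OCc1ccccc1 | intermediate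
18 | C11 triflate of 17 | CC(C)(C)[Si](C)(C)O[C@H]1[C@]2(C)[C@@H](OS(=O)(=O)C(F)(F)F)[C@@H]3C(C)=CC(=O)C[C@]3(C)[C@@]1(OC)C[C@H]2OCc1ccccc1 | intermediate
19 | tetracyclic cage enone: cyclobutane C1–C5–C6–C11 closed, C12(OSi) still bridging C7 and C10 | CC(C)(C)[Si](C)(C)O[C@H]1[C@]2(C)[C@@H]3[C@H]4C(=O)C=C(C)[C@@H]3[C@@]4(C)[C@@]1(OC)C[C@H]2OCc1ccccc1 | intermediate
20 | cage C12 carbinol (desilylated 19) | O[C@H]1[C@]2(C)[C@@H]3[C@H]4C(=O)C=C(C)[C@@H]3[C@@]4(C)[C@@]1(OC)C[C@H]2OCc1ccccc1 | intermediate
21 | C7 acetoxy methoxy ketal of 22 (C7 epimers) | O=C[C@]1(C)[C@@H]2[C@H]3C(=O)C=C(C)[C@@H]2[C@@]3(C)C(OC)(OC(C)=O)C[C@H]1OCc1ccccc1 | intermediate (not isolated)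
22 | tricyclic C12 aldehyde, C7 ketone, C2 enone, C9 benzyl ether | O=C[C@]1(C)[C@@H]2[C@H]3C(=O)C=C(C)[C@@H]2[C@@]3(C)C(=O)C[C@H]1OCc1ccccc1 | intermediate
23 | C12 primary alcohol of 22 | OC[C@]1(C)[C@@H]2[C@H]3C(=O)C=C(C)[C@@H]2[C@@]3(C)C(=O)C[C@H]1OCc1ccccc1 | intermediate
24 | angelic acid, (Z)-2-methylbut-2-enoic acid | C/C=C(/C)C(=O)O | starting material
25 | angelic 2,4,6-trichlorobenzoic anhydride | C/C=C(/C)C(=O)OC(=O)c1c(Cl)cc(Cl)cc1Cl | intermediate (not isolated)
26 | C12 angelate, C9 benzyl ether, C7 ketone | C/C=C(/C)C(=O)OC[C@]1(C)[C@@H]2[C@H]3C(=O)C=C(C)[C@@H]2[C@@]3(C)C(=O)C[C@H]1OCc1ccccc1 | intermediate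
27 | C12 angelate, C9 alcohol, C7 ketone | C/C=C(/C)C(=O)OC[C@]1(C)[C@@H]2[C@H]3C(=O)C=C(C)[C@@H]2[C@@]3(C)C(=O)C[C@H]1O | intermediate
28 | acetaldehyde | CC=O | starting material
29 | C12 angelate, C9 acetate, C7 alcohol (trans to C9–OAc) | C/C=C(/C)C(=O)OC[C@]1(C)[C@@H]2[C@H]3C(=O)C=C(C)[C@@H]2[C@@]3(C)[C@H](O)C[C@H]1OC(C)=O | intermediate
30 | 3-methylbut-2-enoic acid (senecioic acid) | CC(C)=CC(=O)O | starting material
31 | senecioic 2,4,6-trichlorobenzoic anhydride | CC(C)=CC(=O)OC(=O)c1c(Cl)cc(Cl)cc1Cl | intermediate (not isolated)
32 | target: C12 angelate, C7 senecioate, C9 acetate of the tricyclic enone | C/C=C(/C)C(=O)OC[C@]1(C)[C@@H]2[C@H]3C(=O)C=C(C)[C@@H]2[C@@]3(C)[C@H](OC(=O)C=C(C)C)C[C@H]1OC(C)=O | target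

**Step count and risks**

Total step count: 19. Longest linear sequence: 17 steps (steps 1–6 and 9–19; steps 7–8 make the diene).

Steps most likely to fail:

1. Step 4 (Proposed new method). The strong chiral acid may start cationic polymerization of the vinyl ether, the first bond may form at the free ring position C5 with rearomatization, or the ion pair may give poor enantiofacial or endo/exo discrimination. Fallback, from 4 and 5: the cycloaddition is run with the achiral promoter Me3SiOSO2CF3 (CH2Cl2, −78 °C, aqueous work-up), the known racemic quinone-monoketal (5+2) process, to racemic 8, which is reduced as in step 5 to racemic 9. Racemic 9 is esterified with (S)-2-methoxy-2-phenylacetic acid (N,N'-dicyclohexylcarbodiimide, 4-(dimethylamino)pyridine); the diastereomeric ester of the required enantiomer, the (S)-O-methylmandelate of 9 F1, is separated by chromatography or crystallization and saponified (LiOH, THF–H2O) to enantiopure 9, where the main route is rejoined.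

2. Step 9. The β,β-disubstituted enone may be too poor a dienophile, so that the diene decomposes before cycloaddition, or exo-facial selectivity may erode at the temperature needed. Fallback, from 10: a Lewis-acid-mediated stepwise annulation replaces the thermal cycloaddition. Commercial 4-methoxypent-3-en-2-one is silylated (Me3SiOSO2CF3, Et3N) to (E)-4-methoxy-2-(trimethylsilyloxy)penta-1,3-diene F2. TiCl4-promoted Mukaiyama–Michael addition of its CH2 terminus to C6 of 10 (CH2Cl2, −78 °C), followed by intramolecular Michael addition of the resulting C5 enolate with loss of methanol, gives the tricyclic C11 ketone C2 enone F3. Chemoselective reduction of the saturated C11 ketone (NaBH4, MeOH–CH2Cl2, −78 °C) then gives 17.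

3. Step 12. Elimination, ionization with skeletal rearrangement of the neopentyl-type triflate, or γ-deprotonation of the enone may outrun the 4-exo-tet closure; the step also depends on the axial hydride delivery of step 10. Fallback, from 15: a Norrish–Yang photocyclization forms the C1–C11 bond instead. Adduct 15 is irradiated as its trifluoroacetate salt (300 nm, MeCN; protonation suppresses amine quenching), so that the excited C11 ketone abstracts the syn-axial allylic hydrogen on C1 and the 1,4-biradical closes to the C11 cyclobutanol F4. This is converted (KN(SiMe3)2, PhOC(S)Cl) into the O-phenyl thionocarbonate F5 and deoxygenated (Barton–McCombie, Bu3SnH, azobisisobutyronitrile, PhMe, 90 °C) to the caged silyl enol ether F6, the cage allowing only one configuration at C11. Treatment with 1 M HCl unmasks the enone and gives 19.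

Further compounds
F1 | step 4 | (S)-O-methylmandelate of 9 (ester at the bridging carbinol, required enantiomer of the bicyclooctenone) | CO[C@H](C(=O)O[C@H]1[C@]2(C)C(=O)C=C(C)[C@@]1(OC)C[C@H]2OCc1ccccc1)c1ccccc1
F2 | step 9 | (E)-4-methoxy-2-(trimethylsilyloxy)penta-1,3-diene | C=C(O[Si](C)(C)C)/C=C(\C)OC
F3 | step 9 | tricyclic C11 ketone C2 enone (C11 ketone of 17) | CC(C)(C)[Si](C)(C)O[C@H]1[C@]2(C)C(=O)[C@@H]3C(C)=CC(=O)C[C@]3(C)[C@@]1(OC)C[C@H]2OCc1ccccc1
F4 | step 12 | C11 cyclobutanol from Norrish–Yang closure of 15 (C1–C11 bond formed; silyl enol ether and amine retained) | CC(C)(C)[Si](C)(C)O[C@H]1[C@]2(C)[C@]3(O)[C@H]4C(O[Si](C)(C)C(C)(C)C)=CC(C)(N(C)C)[C@@H]3[C@@]4(C)[C@@]1(OC)C[C@H]2OCc1ccccc1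
F5 | step 12 | O-phenyl thionocarbonate of F4 | CC(C)(C)[Si](C)(C)O[C@H]1[C@]2(C)[C@]3(OC(=S)Oc5ccccc5)[C@H]4C(O[Si](C)(C)C(C)(C)C)=CC(C)(N(C)C)[C@@H]3[C@@]4(C)[C@@]1(OC)C[C@H]2OCc1ccccc1
F6 | step 12 | C11-deoxygenated cage with silyl enol ether and amine (masked form of 19) | CC(C)(C)[Si](C)(C)O[C@H]1[C@]2(C)[C@@H]3[C@H]4C(O[Si](C)(C)C(C)(C)C)=CC(C)(N(C)C)[C@@H]3[C@@]4(C)[C@@]1(OC)C[C@H]2OCc1ccccc1
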